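The runs come from a simulation from invented constants; scatter was added.

1. The closed, stirred vessel held substrate, reagent and capture agent at constant temperature. Red and green were run earlier; alpha, beta and delta were new.

| setting | red | green | alpha | beta | delta |
|---|---|---|---|---|---|
| substrate | 0.30 M | 0.30 M | 0.30 M | 0.30 M | 0.30 M |
| reagent | 2.1 equiv | 3.1 equiv | 2.50 equiv | 3.00 equiv | 4.00 equiv |
| capture agent | 0.015 M | 0.015 M | 0.0150 M | 0.0150 M | 0.0150 M |
| remark | run made earlier | run made earlier |  |  |  |
| time |  |  | 10 h | 10 h | 10 h |

| run | time / h | first product / % | triple product / % | substrate / % |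
|---|---|---|---|---|
| red | 0.417 | 15.9 | 0.3 | 80.0 |
| red | 1.00 | 28.0 | 1.2 | 58.3 |
| red | 2.00 | 30.5 | 0.3 | 37.5 |
| red | 5.00 | 25.2 | 0.7 | 9.4 |
| green | 0.417 | 23.1 | 0 | 71.3 |
| green | 1.00 | 33.7 | 0.2 | 45.0 |
| green | 2.00 | 34.0 | 0 | 20.7 |
| green | 5.00 | 18.4 | 3.6 | 3.5 |

(standard deviation of a reading: 1 percentage point)

- final first product, as a percentage of the substrate charged, for each flask in turn (alpha, beta, delta)

2. I counted halvings. Green's first product fell from 34.0% to 18.4% between the readings at 2.00 h and 5.00 h. That gave, as a reading with its scatter, the net halving time, the time in which first product halves with supply from substrate included: 3.39 h.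

3. I assumed this loss was pseudo-first-order in first product, with a rate constant proportional to the reagent charged, so I scaled the halving time inversely with the equivalents.

4. I turned the question round. For first product to lose no more than one halving in the 5.00 h after the last reading, the halving time had to be at least that long. But alpha's scaled value was 4.20 h, shorter than that span, and green's span held 1.47 halvings.

5. I interpolated the amounts at 5.00 h linearly in equivalents between red and green, extending the line for delta. Halving from there, I reckoned 9.85% for alpha, 7.09% for beta and 3.28% for delta.

6. The forecast gave 18%, 13% and 7%, higher than my beta figure at its second point, and said the loss “depends only weakly on reagent”.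

7. The flasks gave 10.6%, 6.59% and 2.03%.

    substrate + first product → side product (k = 0.0190 /M/min)
    substrate + reagent → first product + by-product (k = 0.0140 /M/min)
    reagent + first product → bis adduct + by-product (k = 0.0100 /M/min)
    reagent + triple product → tetra adduct + by-product (k = 0.0160 /M/min)
    reagent + bis adduct → triple product + by-product (k = 3.00 × 10⁻⁴ /M/min)
    bis adduct + capture agent → trapped intermediate (k = 0.0160 /M/min)

In alpha, the step from substrate to first product had 94% of its turnover up to 10.0 h behind it at 5.00 h, while the step from first product to bis adduct reached half of its turnover up to that time at 3.17 h; reagent stood at 41.6% of its charge at 10.0 h. Applying the scaled halving time to alpha's 23.5% at 5.00 h gives 10.3% at 10.0 h, and applying beta's scaled time to its 19.9% gives 7.41%, where beta held 6.59%.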